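The earlier runs and the new flask were computed for substances that don't exist; noise was put on by code.

Blackboard note on the flasks maple, oak and elm

- Temperature comes first: the blue run stands at −5 °C with second substrate at 1.4 mM, the ochre run at 25 °C with second substrate at 2.2 mM, and from these two runs we must judge three new flasks.

| setting | blue | ochre | maple | oak | elm |
|---|---|---|---|---|---|
| starting material | 1 mM | 1 mM | 1.0 mM | 1.0 mM | 1.0 mM |
| second substrate | 1.4 mM | 2.2 mM | 1.00 mM | 1.00 mM | 1.00 mM |
| free enzyme | 0.10 µM | 0.10 µM | 0.10 µM | 0.10 µM | 0.10 µM |
| temperature | −5 °C | 25 °C | 0 °C | 50 °C | 25 °C |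
| remark | run made earlier | run made earlier |  |  |  |
| time |  |  | 4.0 min | 4.0 min | 4.0 min |

blue run (percent of the starting material charged)

| time / min | target / % | starting material / % |
|---|---|---|
| 0.417 | 1.7 | 100.1 |
| 1.00 | 2.0 | 99.3 |
| 2.00 | 5.1 | 95.2 |
| 3.00 | 8.7 | 92.2 |

ochre run (percent of the starting material charged)

| time / s | target / % | starting material / % |
|---|---|---|
| 15.0 | 1.7 | 97.1 |
| 25.0 | 2.9 | 94.0 |
| 40.0 | 4.4 | 88.2 |
| 50.0 | 8.7 | 86.2 |

(each reading ± 1 percentage point)

- the flask that comes out highest in amount of target, in percent of the starting material charged, or "all alike" when all lie within 1.5 percentage points (maple / oak / elm / all alike)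
- target at the end, in percent of the starting material charged, maple
- target at the end, in percent of the starting material charged, oak
- target at the end, in percent of the starting material charged, elm



- The bench rule says that what leaves as starting material arrives as target, so we can read c(target) off the fall of c(starting material) without asking about time.
- In blue the rule stands: the last reading has target at 8.7 % against a loss of 7.80 %, a gap smaller than the scatter of 1 percentage point.
- In ochre the rule breaks: the gain of c(target) over the loss of c(starting material) at the last reading is 0.630, and we carry this reading as the share, the part of the loss that arrives as target, the field's selectivity. The share belongs to the moment of its reading, and blue's last reading gives 1.12, so the border of the rule lies somewhere between these two runs, which differ in second substrate, temperature and time of reading.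
- Our own reckoning is for elm, which has ochre's temperature. Ochre's fall of 0.166 min⁻¹, kept unchanged over 4.0 min, removes 66.2 %, and the share, held by assumption at ochre's reading, turns that into 41.8 % target.
- The forecast picks elm, with maple at 12 % (8 % to 16 %), oak at 17 % (4 % to 40 %) and elm at 21 % (13 % to 32 %), holding that “that path grows with temperature”. Its elm lies below ours.
- The flasks give 18.9 % in maple, 33.1 % in oak and 56.0 % in elm, so elm stands highest, as the forecast picked.

    starting material → uncatalysed product (k = 1.70 × 10⁻⁴ s⁻¹, Ea = 91.0 kJ mol⁻¹)
    starting material + free enzyme ⇌ complex A (K = 1900 M⁻¹, k = 4.80 × 10⁷ M⁻¹ s⁻¹, Ea = 9.00 kJ mol⁻¹, ΔH = −30.0 kJ mol⁻¹)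
    complex B → free enzyme + second product (k = 430 s⁻¹, Ea = 58.0 kJ mol⁻¹)
    free enzyme → unfolded enzyme (k = 8.00 × 10⁻⁵ s⁻¹, Ea = 216 kJ mol⁻¹)
    target ⇌ isomer of the product (K = 0.760, k = 0.0220 s⁻¹, Ea = 74.0 kJ mol⁻¹, ΔH = −11.0 kJ mol⁻¹)
    complex A → free enzyme + target (k = 160 s⁻¹, Ea = 48.0 kJ mol⁻¹)
    second substrate + free enzyme ⇌ complex B (K = 9900 M⁻¹, k = 1.30 × 10⁷ M⁻¹ s⁻¹, Ea = 14.0 kJ mol⁻¹, ΔH = −17.0 kJ mol⁻¹)
    (constants at 25 °C)

- In elm the share at the end is 0.565, below ochre's reading, with 41.7 % standing as isomer of the product. The relaxation half-life of target and isomer of the product by their own step in elm is 0.227 min, far shorter than the 4.0 min of the run, and elm ends with isomer over target at 0.745 beside an equilibrium constant of 0.76 at 25 °C.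
- A neighbour of elm with 6.0 × 10⁻⁵ mM free enzyme keeps 13 % starting material, so the share promises 54.8 % target. The computed flask gives 50.3 %.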